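The target is cut at the methylene bridge into chromene ketone 21 and the dearomatised ring. That carbocycle (the quaternary C(Me)(geranyl), its two flanking C–O carbons, the acetyl-bearing carbon, the ring C=O and the CH2-bearing carbon) is grown from a four-membered ring. Cyclobutenone 7, made from methyl(geranyl)ketene and ethoxyacetylene, takes up a second ethoxyacetylene in one thermal cascade (4π opening, [2+2], 4π opening, 6π closure). This inserts two carbons and exploits the alternating 1,3,5-oxygenation around the sp3 carbon. Hydrolysis gives an achiral trione; C-acetylation, resolution and an iminium-mediated methylene coupling with 21 finish the synthesis.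

Key step: step 3

Remark: the target is handled in the enol tautomer of its SMILES, triones are written as the corresponding enols, and (4R) refers to this tautomer. Geranyl = (2E)-3,7-dimethylocta-2,6-dien-1-yl. The absolute configuration is selected by resolution in step 6, not by an enantioselective reaction.

Step 1
Reactants: 1 propanoic acid; 2 geranyl bromide
Product: 3 rac-(4E)-2,5,9-trimethyldeca-4,8-dienoic acid
Conditions: LDA (2.2 equiv), THF–DMPU, 0 °C; then 2, −78 °C to rt; aq. HCl
Reagents that add atoms: none
Why: Carboxylic acid dianion alkylation: the α-carbon of the propanoate dianion should displace the primary allylic bromide by SN2 without touching the (E)-alkene, and the racemic α-stereocentre disappears when the ketene is formed in step 2.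

Step 2
Reactants: 3 rac-(4E)-2,5,9-trimethyldeca-4,8-dienoic acid; 4 ethoxyacetylene
Product: 7 rac-3-ethoxy-4-geranyl-4-methylcyclobut-2-en-1-one, via acid chloride 5 (not isolated), via ketene 6 (not isolated)
Conditions: (COCl)2, DMF (cat.), CH2Cl2, 0 °C to rt; concentrate; then 4 (2 equiv), Et3N, Et2O, rt to 35 °C
Reagents that add atoms: none
Why: Dehydrochlorination of 5 gives dialkylketene 6, which should be captured in situ by the electron-rich alkyne in a thermal ketene–alkyne [2+2] cycloaddition whose regiochemistry (ketene C=O carbon to the unsubstituted alkyne carbon) follows from the polarisation of the ynol ether; the ring stereocentre forms as a racemate.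

Step 3
Reactants: 7 rac-3-ethoxy-4-geranyl-4-methylcyclobut-2-en-1-one; 4 ethoxyacetylene
Product: 11 rac-3,5-diethoxy-6-geranyl-6-methylcyclohexa-2,4-dien-1-one, via vinylketene 8 (not isolated), via vinylcyclobutenone 9 (not isolated), via dienylketene 10 (not isolated)
Conditions: 4 (3 equiv), toluene, 90 °C, sealed tube
Reagents that add atoms: none
Why: Thermal conrotatory 4π ring-opening of 7 gives vinylketene 8, which adds the ynol ether in a [2+2] cycloaddition to give 4-vinylcyclobutenone 9; a second 4π opening to dienylketene 10 and a disrotatory 6π electrocyclisation then give the cyclohexa-2,4-dienone. The closest known reaction type is the Danheiser benzannulation of a cyclobutenone with an alkoxyalkyne, here ending at the dienone stage because the terminal carbon is fully substituted. The only ring closed is the carbocycle, by 6π-electrocyclic closure between the ketene carbon and the C(Me)(geranyl) terminus, so that the four ring atoms of 7 and the two alkyne carbons make up the six-membered ring. The new quaternary stereocentre forms without control, which is accepted because step 4 converts it into a non-stereogenic carbon and the configuration is fixed in steps 5 and 6. The step needs the [2+2] regiochemistry that places the second ethoxy group 1,3 to the first, secured by the polarisation of the ynol ether (ketene C=O carbon to the unsubstituted alkyne carbon), and it needs bimolecular capture of 8 to outrun [1,5]-hydrogen shift and dimerisation, secured by excess alkyne. Should 8 react instead as a diene in a [4+2] sense, the isomeric 3,5-diethoxy-2,5-dienone would hydrolyse to the same trione 12.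

Step 4
Reactants: 11 rac-3,5-diethoxy-6-geranyl-6-methylcyclohexa-2,4-dien-1-one
Product: 12 4-geranyl-3,5-dihydroxy-4-methylcyclohexa-2,5-dien-1-one (achiral enol form of the 1,3,5-trione)
Conditions: 1 M HCl, THF, rt
Reagents that add atoms: water, O
Why: Acid-catalysed enol ether hydrolysis should unmask both C–O carbons to give the trione in its enol form, which has a mirror plane through C1 and C4, so that the racemic quaternary centre of 11 becomes non-stereogenic.

Step 5
Reactants: 12 4-geranyl-3,5-dihydroxy-4-methylcyclohexa-2,5-dien-1-one
Product: 14 rac-2-acetyl-4-geranyl-3,5-dihydroxy-4-methylcyclohexa-2,5-dien-1-one, via enol acetate 13 (not isolated)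
Conditions: AcCl (1.0 equiv), Et3N, CH2Cl2, 0 °C; then DMAP (cat.), rt
Reagents that add atoms: acetyl chloride, CC(=O)Cl
Why: O-Acetylation followed by DMAP-catalysed O-to-C acyl migration (enol ester to β-triketone rearrangement) should place the acetyl group on one of the two equivalent ring CH carbons between two carbonyl groups, which makes C4 a stereocentre and therefore gives the racemate.

Step 6
Reactants: 14 rac-2-acetyl-4-geranyl-3,5-dihydroxy-4-methylcyclohexa-2,5-dien-1-one
Product: 15 (4R)-2-acetyl-4-geranyl-3,5-dihydroxy-4-methylcyclohexa-2,5-dien-1-one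
Conditions: preparative SFC, amylose tris(3,5-dimethylphenylcarbamate) phase, CO2/MeOH (0.1% HCO2H)
Reagents that add atoms: none
Why: Chromatographic resolution on a chiral stationary phase should separate the two enantiomers of the acidic β-triketone, the (4R)-enantiomer being collected; the quaternary centre cannot epimerise, so the configuration chosen here persists to the target.

Step 7
Reactants: 16 phloroglucinol; 17 hexanoyl chloride
Product: 18 1-(2,4,6-trihydroxyphenyl)hexan-1-one
Conditions: AlCl3, PhNO2–CH2Cl2, rt to 50 °C; aq. HCl
Reagents that add atoms: none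
Why: Friedel–Crafts acylation of the symmetrical, strongly activated arene should stop after one acyl group has been introduced because the product is deactivated and chelated to aluminium.

Step 8
Reactants: 18 1-(2,4,6-trihydroxyphenyl)hexan-1-one; 19 3-methylbut-2-enal
Product: 21 1-(5,7-dihydroxy-2,2-dimethyl-2H-chromen-8-yl)hexan-1-one, via quinone methide 20 (not isolated)
Conditions: ethylenediammonium diacetate (cat.), toluene, 90 °C
Reagents that add atoms: none
Why: Amine-catalysed Knoevenagel-type condensation at a free ring carbon gives quinone methide 20, which should close by oxa-6π electrocyclisation (formal [3+3] chromene annulation); closure through the oxygen next to the acyl group gives 21, and any isomer from closure through the para oxygen is removed by chromatography.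

Step 9
Reactants: 15 (4R)-2-acetyl-4-geranyl-3,5-dihydroxy-4-methylcyclohexa-2,5-dien-1-one; 21 1-(5,7-dihydroxy-2,2-dimethyl-2H-chromen-8-yl)hexan-1-one
Product: 24 (4R)-2-acetyl-4-geranyl-6-[(8-hexanoyl-5,7-dihydroxy-2,2-dimethyl-2H-chromen-6-yl)methyl]-3,5-dihydroxy-4-methylcyclohexa-2,5-dien-1-one, via Mannich base 22 (not isolated), via methylene trione 23 (not isolated)
Conditions: Eschenmoser's salt, CH2Cl2, 0 °C to rt; then 21, MeCN, 50 °C
Reagents that add atoms: N,N-dimethylmethyleneiminium iodide (Eschenmoser's salt), C=[N+](C)C.[I-]
Why: Mannich reaction at the only free ring carbon of the enolised trione, loss of dimethylamine to the enone 23 and Friedel–Crafts-type conjugate addition of the only free aromatic carbon of 21 (between two hydroxyl groups) should form the methylene bridge without touching the quaternary stereocentre.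

Compound list
1 | propanoic acid | CCC(=O)O | starting material
2 | geranyl bromide, (2E)-1-bromo-3,7-dimethylocta-2,6-diene | BrC/C=C(\C)CCC=C(C)C | starting material
3 | rac-(4E)-2,5,9-trimethyldeca-4,8-dienoic acid | CC(C/C=C(\C)CCC=C(C)C)C(=O)O | intermediate
4 | ethoxyacetylene (ethoxyethyne) | CCOC#C | starting material
5 | (4E)-2,5,9-trimethyldeca-4,8-dienoyl chloride (racemic) | CC(C/C=C(\C)CCC=C(C)C)C(=O)Cl | intermediate (not isolated)
6 | methyl(geranyl)ketene, (4E)-2,5,9-trimethyldeca-1,4,8-trien-1-one | CC(C/C=C(\C)CCC=C(C)C)=C=O | intermediate (not isolated)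
7 | rac-3-ethoxy-4-geranyl-4-methylcyclobut-2-en-1-one | CCOC1=CC(=O)C1(C)C/C=C(\C)CCC=C(C)C | intermediate
8 | vinylketene, 3-ethoxy-4-methyl-4-geranylbuta-1,3-dien-1-one (alkene geometry at the fully substituted C=C not defined) | CCOC(C=C=O)=C(C)C/C=C(\C)CCC=C(C)C | intermediate (not isolated)
9 | 3-ethoxy-4-(1-ethoxy-2-methyl-2-geranylvinyl)cyclobut-2-en-1-one (racemic) | CCOC1=CC(=O)C1C(OCC)=C(C)C/C=C(\C)CCC=C(C)C | intermediate (not isolated)
10 | dienylketene, 3,5-diethoxy-6-methyl-6-geranylhexa-1,3,5-trien-1-one | CCOC(C=C=O)=CC(OCC)=C(C)C/C=C(\C)CCC=C(C)C | intermediate (not isolated)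
11 | rac-3,5-diethoxy-6-geranyl-6-methylcyclohexa-2,4-dien-1-one | CCOC1=CC(=O)C(C)(C/C=C(\C)CCC=C(C)C)C(OCC)=C1 | intermediate
12 | 4-geranyl-3,5-dihydroxy-4-methylcyclohexa-2,5-dien-1-one (achiral) | O=C1C=C(O)C(C)(C/C=C(\C)CCC=C(C)C)C(O)=C1 | intermediate
13 | 3-acetoxy-4-geranyl-5-hydroxy-4-methylcyclohexa-2,5-dien-1-one (racemic) | CC(=O)OC1=CC(=O)C=C(O)C1(C)C/C=C(\C)CCC=C(C)C | intermediate (not isolated)
14 | rac-2-acetyl-4-geranyl-3,5-dihydroxy-4-methylcyclohexa-2,5-dien-1-one | C1=C(O)C(C)(C/C=C(\C)CCC=C(C)C)C(O)=C(C(C)=O)C1=O | intermediate
15 | (4R)-2-acetyl-4-geranyl-3,5-dihydroxy-4-methylcyclohexa-2,5-dien-1-one | C1=C(O)[C@@](C)(C/C=C(\C)CCC=C(C)C)C(O)=C(C(C)=O)C1=O | intermediate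
16 | phloroglucinol | Oc1cc(O)cc(O)c1 | starting material
17 | hexanoyl chloride | CCCCCC(=O)Cl | starting material
18 | 1-(2,4,6-trihydroxyphenyl)hexan-1-one | CCCCCC(=O)c1c(O)cc(O)cc1O | intermediate
19 | 3-methylbut-2-enal | CC(C)=CC=O | starting material
20 | o-quinone methide, 2-hexanoyl-3,5-dihydroxy-6-(3-methylbut-2-enylidene)cyclohexa-2,4-dien-1-one | CCCCCC(=O)C1=C(O)C=C(O)C(=CC=C(C)C)C1=O | intermediate (not isolated)
21 | 1-(5,7-dihydroxy-2,2-dimethyl-2H-chromen-8-yl)hexan-1-one | CCCCCC(=O)c1c(O)cc(O)c2C=CC(C)(C)Oc12 | intermediate
22 | (4R)-2-acetyl-6-(dimethylaminomethyl)-4-geranyl-3,5-dihydroxy-4-methylcyclohexa-2,5-dien-1-one | CN(C)CC1=C(O)[C@@](C)(C/C=C(\C)CCC=C(C)C)C(O)=C(C(C)=O)C1=O | intermediate (not isolated)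
23 | (S)-configured 2-acetyl-4-geranyl-3-hydroxy-4-methyl-6-methylidenecyclohex-2-ene-1,5-dione | C=C1C(=O)[C@@](C)(C/C=C(\C)CCC=C(C)C)C(O)=C(C(C)=O)C1=O | intermediate (not isolated)
24 | (4R)-2-acetyl-4-geranyl-6-[(8-hexanoyl-5,7-dihydroxy-2,2-dimethyl-2H-chromen-6-yl)methyl]-3,5-dihydroxy-4-methylcyclohexa-2,5-dien-1-one | CCCCCC(=O)c1c(O)c(CC2=C(O)[C@@](C)(C/C=C(\C)CCC=C(C)C)C(O)=C(C(C)=O)C2=O)c(O)c2c1OC(C)(C)C=C2 | target

Total step count: 9. Longest linear sequence: 7 steps (steps 1–6 and 9).

Steps most likely to fail

Step 3. The vinylketene may be lost to [1,5]-hydrogen shift or dimerisation, or the alkynyl ether may fragment thermally, before the second cycloaddition takes place. The fallback is an anionic two-carbon ring expansion of the same four-membered ring; it sets out from 7 and comes back at 12. The lithium enolate of ethyl acetate (LDA, THF, −78 °C) is added to the carbonyl group of 7. On warming, the cyclobutenyl alkoxide should open by charge-accelerated 4π ring-opening, and the resulting dienolate should close at its γ-carbon onto the ester (intramolecular Claisen condensation) to give rac-5-ethoxy-6-geranyl-6-methylcyclohex-4-ene-1,3-dione F1. Aqueous HCl in THF then hydrolyses the enol ether of F1 to 12.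

Step 8. The ring closure may not discriminate between the oxygen next to the acyl group and the para oxygen, and a second annulation may give bis-chromenes. The fallback fixes the regiochemistry by protection; it sets out from 18 and comes back at 21. MOMCl and iPr2NEt protect the two non-chelated hydroxyl groups to give 1-[2-hydroxy-4,6-bis(methoxymethoxy)phenyl]hexan-1-one F2. The remaining hydroxyl group is alkylated with 3-chloro-3-methylbut-1-yne (K2CO3, KI, CuI, acetone) to give 1-[2-(2-methylbut-3-yn-2-yloxy)-4,6-bis(methoxymethoxy)phenyl]hexan-1-one F3. Heating (xylene, 140 °C) should trigger the aryl propargyl ether Claisen rearrangement, [1,5]-hydrogen shift and oxa-6π closure, which can only use the single free ortho carbon and the oxygen next to the acyl group, to give 1-[5,7-bis(methoxymethoxy)-2,2-dimethyl-2H-chromen-8-yl]hexan-1-one F4. HCl in MeOH at rt removes the MOM groups of F4 to give 21.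

Step 9. The two halves may each dimerise through the methylene unit, the enone 23 may be captured in a hetero-Diels–Alder reaction by the chromene or geranyl alkenes, and the bridge may scramble on prolonged heating. The fallback reverses the roles of the two partners; it sets out from 21 and comes back at 24. Compound 21 is aminomethylated with Eschenmoser's salt (CH2Cl2, rt) at its only free aromatic carbon to give 1-[6-(dimethylaminomethyl)-5,7-dihydroxy-2,2-dimethyl-2H-chromen-8-yl]hexan-1-one F5, which is isolated. Heating F5 with 15 (toluene, 80 °C) should release the o-quinone methide of the aromatic half, which is captured by the free enol carbon of 15 to give 24.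

Further compounds
F1 | step 3 | rac-5-ethoxy-6-geranyl-6-methylcyclohex-4-ene-1,3-dione | CCOC1=CC(=O)CC(=O)C1(C)C/C=C(\C)CCC=C(C)C
F2 | step 8 | 1-[2-hydroxy-4,6-bis(methoxymethoxy)phenyl]hexan-1-one | CCCCCC(=O)c1c(O)cc(OCOC)cc1OCOC
F3 | step 8 | 1-[2-(2-methylbut-3-yn-2-yloxy)-4,6-bis(methoxymethoxy)phenyl]hexan-1-one | CCCCCC(=O)c1c(OC(C)(C)C#C)cc(OCOC)cc1OCOC
F4 | step 8 | 1-[5,7-bis(methoxymethoxy)-2,2-dimethyl-2H-chromen-8-yl]hexan-1-one | CCCCCC(=O)c1c(OCOC)cc(OCOC)c2C=CC(C)(C)Oc12
F5 | step 9 | 1-[6-(dimethylaminomethyl)-5,7-dihydroxy-2,2-dimethyl-2H-chromen-8-yl]hexan-1-one | CCCCCC(=O)c1c(O)c(CN(C)C)c(O)c2C=CC(C)(C)Oc12
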